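free monomer 0.80 M; initiator 0.84 mol%; time 15 h

    free monomer + initiator → living end + monomer in chains (k1 = 0.00953 M⁻¹ min⁻¹)
    free monomer + living end → monomer in chains + living end, rate k2*[living end]*[free monomer] (k2 = 4.07 M⁻¹ min⁻¹)
    living end + monomer in chains → dead end (k3 = 0.0106 M⁻¹ min⁻¹)

1. average number of monomer units in a chain (chains begun, living or dead) at 15 h
2. part of the free monomer that has reacted at 15 h

Take the easy step first: with the charge still free, a living end adds a unit every 0.307 min. Climb from there. Once the charge sits in chains, a living end dies in about 118 min, far slower than it adds. With free monomer held at its charge, initiator lasts about as long, 131 min. Free monomer by the starting step on its own, with initiator held at its charge, has a half-life of 180 h, long against 15 h. So picture the adding step carrying the monomer, while chains begin and die on a slower clock.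

Now compute only the small thing, the dead ends, as a fraction of the charge. Count monomer in chains as the reacted fraction, since the loading is a small correction. For each unit added, the living ends lost number 0.0106 M⁻¹ min⁻¹ over 4.07 M⁻¹ min⁻¹, times monomer in chains over free monomer. Call that constant ratio the death ratio, 0.00260, a selectivity factor. Summing over conversion, dead ends equal the death ratio times the logarithm of charged over left, less the reacted fraction. The living end and time cancel.

Put dead ends at their ceiling, the loading 0.84 mol%. Free monomer then rests near 1.46%, with an average near 116. My reckoning gives that stop, not a value at 15 h. The forecast gives 188 and 94%, and its ground is this: “Only about 0.004 M of the 0.0067 M initiator ever starts a chain because the monomer runs low”.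

This flask gives 163 and 95.8%. The rule, fed its free monomer left, gives 0.577% dead ends against 0.571% simulated. For the neighbour charged with 0.32 M, it gives 0.425% against 0.422%. This flask is not at rest: by 150 h free monomer has fallen from 4.17% to 1.70%, still above the floor, initiator from 30.5% to 7.27%, and the average from 163 to 125.

(All constants were set for the occasion.)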